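**Retrosynthetic overview**
- Target ⇒ diene diacetate: two Markovnikov C–O bonds (C4–O, C10–O), made last by radical hydration from the convex α-face.
- Diene diacetate ⇒ diene tetraol (two ester C–O bonds) ⇒ triene diol: the C11–O and C13–O bonds, by hydroxyl-directed dihydroxylation of one of three exocyclic methylenes.
- Triene diol ⇒ (−)-dehydrocostus lactone by 1,2-reduction of the α-methylene lactone; the lactone supplies all fifteen skeletal carbons and the C1, C5, C6 and C7 stereocenters.
- Ring formation: none. The cis-fused five/seven-membered skeleton is bought intact. The lactone is opened first (so the radical hydration never meets a conjugated alkene), the side-chain alkene is oxygenated second (it alone has an allylic OH), and C4/C10 are set last.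

Assumption: bulk (−)-dehydrocostus lactone from costus root oil counts as a cheap commercial starting material; guaiane numbering is used (C1/C5 ring fusion, C15 on C4, C14 on C10, C7 bearing C11 with C12 and C13), and the target SMILES decodes to 1αH,5αH,7αH with 4α-, 6α- and 10α-OH (1R,4R,5S,6S,7R,10R), the same absolute series as this lactone.

**Route**

Step 1
Reactants: 1 (−)-dehydrocostus lactone
Product: 3 (1αH,5αH,7αH)-guaia-4(15),10(14),11(13)-triene-6α,12-diol, via lactol 2 (not isolated)
Conditions: i-Bu2AlH (4.5 equiv), CH2Cl2, −78 → 0 °C; aq. potassium sodium tartrate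
Reagents that add atoms: none
Why: Lactone-to-diol reduction with i-Bu2AlH proceeds in the 1,2 sense through the aluminium lactol, leaves the three 1,1-disubstituted alkenes alone, and neither creates nor disturbs a stereocenter.

Step 2
Reactants: 3 (1αH,5αH,7αH)-guaia-4(15),10(14),11(13)-triene-6α,12-diol
Product: 4 (1αH,5αH,7αH)-guaia-4(15),10(14)-diene-6α,11,12,13-tetraol
Conditions: OsO4 (2 mol %), quinuclidine N-oxide monohydrate (1.1 equiv), CH2Cl2, −20 °C
Reagents that add atoms: quinuclidine N-oxide, [O-][N+]12CCC(CC1)CC2; water, O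
Why: Proposed new method: site-selective, hydrogen-bond-directed catalytic syn-dihydroxylation, in which the OsO4·quinuclidine adduct (regenerated by the N-oxide, turned over by the hydrate water) has electron-rich oxo ligands that accept hydrogen bonds from the allylic 12-OH and the flanking 6α-OH in non-coordinating CH2Cl2, so the [3+2] addition is delivered to C11=C13 and should outrun the two ring methylenes, which can dock through one homoallylic hydroxyl at best, while 1.1 equiv of oxidant caps conversion at one alkene and no stereocenter arises because C11 ends with two identical CH2OH arms; the closest known reaction type is the stoichiometric OsO4/TMEDA directed dihydroxylation of allylic alcohols and its amine N-oxide catalytic variant, used so far for facial control in cyclic allylic alcohols and amides, not for choosing one of three like alkenes under catalytic turnover.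

Step 3
Reactants: 4 (1αH,5αH,7αH)-guaia-4(15),10(14)-diene-6α,11,12,13-tetraol
Product: 5 (1αH,5αH,7αH)-guaia-4(15),10(14)-diene-6α,11,12,13-tetraol 12,13-diacetate
Conditions: Ac2O (2.2 equiv), pyridine, CH2Cl2, 0 °C
Reagents that add atoms: acetic anhydride, CC(=O)OC(C)=O
Why: Selective O-acylation without DMAP acetylates the two primary hydroxyls far faster than the hindered secondary 6-OH and the tertiary 11-OH, and the two CH2OAc arms are identical so C11 stays non-stereogenic.

Step 4
Reactants: 5 (1αH,5αH,7αH)-guaia-4(15),10(14)-diene-6α,11,12,13-tetraol 12,13-diacetate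
Product: 7 (1R,4R,5S,6S,7R,10R)-guaiane-4α,6α,10α,11,12,13-hexaol 12,13-diacetate, via bis-hydroperoxide 6 (not isolated)
Conditions: Co(acac)2 (25 mol %), PhSiH3 (4 equiv), O2 (1 atm), THF, 0 °C → rt; then PPh3 (2.5 equiv)
Reagents that add atoms: dioxygen, O=O
Why: Double Mukaiyama hydration (metal-hydride hydrogen-atom transfer) puts H on each terminal CH2, the tertiary C4 and C10 radicals are trapped by O2 from the convex α-face of the cis-fused hydroazulene (the face of H-1 and H-5, away from the β-oriented C7 side chain), and PPh3 reduces the hydroperoxides to the 4α- and 10α-alcohols with β-methyls.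

**Compound list**

1 | (−)-dehydrocostus lactone, (1αH,5αH,7αH)-guaia-4(15),10(14),11(13)-trien-12,6α-olide, (3aS,6aR,9aR,9bS)-3,6,9-trimethylidenedecahydroazuleno[4,5-b]furan-2-one | C=C3[C@@H]1CCC(=C)[C@@H]2CCC(=C)[C@@H]2[C@H]1OC3=O | starting material
2 | lactol, 6α,12-epoxy-(1αH,5αH,7αH)-guaia-4(15),10(14),11(13)-trien-12-ol (C12 epimers, present as its aluminium alkoxide) | C=C3[C@@H]1CCC(=C)[C@@H]2CCC(=C)[C@@H]2[C@H]1OC3O | intermediate (not isolated)
3 | (1αH,5αH,7αH)-guaia-4(15),10(14),11(13)-triene-6α,12-diol (exocyclic methylenes at C4 and C10, 6α-OH, 7β-(3-hydroxyprop-1-en-2-yl)) | C=C(CO)[C@@H]1CCC(=C)[C@@H]2CCC(=C)[C@@H]2[C@H]1O | intermediate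
4 | (1αH,5αH,7αH)-guaia-4(15),10(14)-diene-6α,11,12,13-tetraol (7β-C(OH)(CH2OH)2) | OCC(O)(CO)[C@@H]1CCC(=C)[C@@H]2CCC(=C)[C@@H]2[C@H]1O | intermediate
5 | (1αH,5αH,7αH)-guaia-4(15),10(14)-diene-6α,11,12,13-tetraol 12,13-diacetate | CC(=O)OCC(O)(COC(C)=O)[C@@H]1CCC(=C)[C@@H]2CCC(=C)[C@@H]2[C@H]1O | intermediate
6 | bis-hydroperoxide, 4α,10α-bis(hydroperoxy)-(1αH,5αH,7αH)-guaiane-6α,11,12,13-tetraol 12,13-diacetate | CC(=O)OCC(O)(COC(C)=O)[C@@H]1CC[C@@](C)(OO)[C@@H]2CC[C@@](C)(OO)[C@@H]2[C@H]1O | intermediate (not isolated)
7 | CNP0179913.1, (1R,4R,5S,6S,7R,10R)-guaiane-4α,6α,10α,11,12,13-hexaol 12,13-diacetate (1αH,5αH,7αH; 4β- and 10β-methyl) | CC(=O)OCC(O)(COC(C)=O)[C@@H]1CC[C@@](C)(O)[C@@H]2CC[C@@](C)(O)[C@@H]2[C@H]1O | target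

**Step count and risks**

Total step count: 4. Longest linear sequence: 4 steps, from 1 to 7.

The three steps most likely to fail, in this order:

Step 2 (the new reaction). The oxidant may not discriminate well enough: the 6α-OH could steer osmylation to C4=C15, or turnover could be slow. The fallback uses known chemistry, sets out from 3 and comes back at 4. Hydroxyl-directed epoxidation with VO(acac)2 (5 mol %) and t-BuOOH in CH2Cl2 at 0 °C, which is specific for the allylic-alcohol alkene, gives 11,13-epoxy-(1αH,5αH,7αH)-guaia-4(15),10(14)-diene-6α,12-diol F1 as a C11 epimer mixture, which is of no consequence. Dilute HClO4 in THF/H2O at 0 °C then opens the oxirane with water; either regiochemistry gives the same triol unit, so 4 results.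

Step 4. Trapping of the C10 radical in the flexible seven-membered ring may be poorly face-selective, or reversible hydrogen-atom transfer may isomerise the methylenes. The fallback sets out from 4 and comes back at 7. mCPBA with NaHCO3 in CH2Cl2 at 0 °C epoxidises both methylenes from the convex α-face, with the 6α-OH guiding the peracid at C4=C15, to give 4α,15:10α,14-diepoxy-(1αH,5αH,7αH)-guaiane-6α,11,12,13-tetraol F2. LiAlH4 in THF (0 °C → reflux) opens both oxiranes at their CH2 ends with retention of the tertiary C–O bonds to give (1αH,5αH,7αH)-guaiane-4α,6α,10α,11,12,13-hexaol F3. Ac2O in pyridine, as in step 3, then acetylates only the two primary hydroxyls to give 7.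

Step 3. Over-acetylation at 6-OH or stalling at the monoacetate is possible. The fallback sets out from 4 and comes back at 5. It replaces reagent control by enzyme recognition: immobilised Candida antarctica lipase B (Novozym 435) with vinyl acetate in THF at 40 °C accepts only unhindered primary hydroxyls and passes through (1αH,5αH,7αH)-guaia-4(15),10(14)-diene-6α,11,12,13-tetraol 12-monoacetate F4 on the way to 5.

**Further compounds**

F1 | step 2 | 11,13-epoxy-(1αH,5αH,7αH)-guaia-4(15),10(14)-diene-6α,12-diol (C11 epimers) | OCC3(CO3)[C@@H]1CCC(=C)[C@@H]2CCC(=C)[C@@H]2[C@H]1O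
F2 | step 4 | 4α,15:10α,14-diepoxy-(1αH,5αH,7αH)-guaiane-6α,11,12,13-tetraol | OCC(O)(CO)[C@@H]1CC[C@@]3(OC3)[C@@H]2CC[C@@]4(OC4)[C@@H]2[C@H]1O
F3 | step 4 | (1αH,5αH,7αH)-guaiane-4α,6α,10α,11,12,13-hexaol | OCC(O)(CO)[C@@H]1CC[C@@](C)(O)[C@@H]2CC[C@@](C)(O)[C@@H]2[C@H]1O
F4 | step 3 | (1αH,5αH,7αH)-guaia-4(15),10(14)-diene-6α,11,12,13-tetraol 12-monoacetate (C11 epimers) | CC(=O)OCC(O)(CO)[C@@H]1CCC(=C)[C@@H]2CCC(=C)[C@@H]2[C@H]1O
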